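**Early readings.** At early times single product is already high in both earlier runs: 16.7% on Sunday and 19.0% on Monday at 0.250 min. It then falls while substrate stays near 65.8%.

| flask | substrate | partner | remark | time |
|---|---|---|---|---|
| Sunday's | 7 mM | 0.50 equiv | run made earlier |  |
| Monday's | 11 mM | 0.50 equiv | run made earlier |  |
| flask | 5.0 mM | 0.500 equiv |  | 2.5 min |

- Sunday's (time / min: single product / %, substrate / %): 0.250: 16.7, 68.9; 0.417: 16.7, 65.9; 0.833: 15.2, 64.7; 1.50: 10.3, 65.8; 3.00: 5.9, 68.4
- Monday's (time / min: single product / %, substrate / %): 0.250: 19.0, 64.4; 0.833: 14.8, 64.0; 1.33: 11.6, 65.7; 2.00: 8.5, 65.6; 3.00: 5.7, 67.5

(readings scatter by 0.5 percentage points)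

1. equivalents of partner to substrate, everything else as given, that leave most single product at 2.5 min
2. the amount of single product then, in percent of the substrate charged
3. the amount of single product with the amounts as given

**Bench rule.** Take the quick stage with partner, the limiting reagent, as finished, and treat the later fall of single product as first-order. The fade constant λ is then the logarithm of the ratio of two readings, divided by the time between them. From 0.833 min to 3.00 min, Sunday's run gives 0.437 /min and Monday's gives 0.440 /min. These agree, although the substrate charges differ by a factor of 1.57, so the mean is λ = 0.439 /min.

**The border.** The rule fails while single product is still forming: Sunday's reading holds at 16.7% up to 0.417 min. If that stage stretches inversely with concentration, the border in the flask lies at 0.584 min, and 2.5 min is later. Starting from the mean of 15.2% and 14.8% at 0.833 min, the reckoning made here gives 7.22% for the flask. λ gives a fall and not a height, and this reckoning offers no best charge.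

**Forecast.** With M for single product, the forecast holds that “M decays at a rate independent of concentration”. It gives 7.3% as charged, slightly above the reckoning here, and 8% at 0.7 equiv.

**Result.** The flask gives 6.79% as charged and 8.81% at 1.16 equiv.

    substrate + partner ⇌ single product (K = 710 /M, k = 9.20 /M/s)
    substrate + partner → other mono adduct (k = 6.10 /M/s)
    partner + single product → double product (k = 6.70 /M/s)
    partner + other mono adduct → double product (k = 18.0 /M/s)
    partner → decomposed reagent (k = 0.00800 /s)

At 2.5 min the flask keeps 69% of its substrate but 2.6% of its partner. The neighbour flask, with the same charges but read at 40 s, holds 15.1% of single product, and λ carries that neighbour's reading on to 6.76% at 2.5 min.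

The data are calculated for an exercise, and the scatter is random.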